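**Retrosynthetic overview**
- Target 13 ⇐ 12 by N–S cleavage; 12 ⇐ 10 by C3 bromination of the N-mesylindole.
- 10 ⇐ 7 by disconnecting C3–C3a: the acetal carbon of an N-(2,2-diethoxyethyl)sulfonanilide attacks the arene as an oxocarbenium ion. This is the only ring closure (the pyrrole ring); the benzene ring is bought.
- Feature: on the benzene ring of the indole, C3a is the only C–H carbon ortho to N1 (C7 carries Br) and it is para to the C6 methoxy group, so an electrophile tethered to N1 through C2 has one possible and electronically favoured site.
- 7 ⇐ 5 + 6 (N1–C2 bond by N-alkylation); 5 ⇐ 3 + 4 (N-mesylation); 3 ⇐ 1 + 2 (bromination para to NH2).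

Key step: step 4

Remark: the target has no stereogenic element, so it is a single achiral compound and no stereocontrol is needed. The only stereocentre on the way, C3 of the unisolated indoline 9, is racemic and is removed by the elimination.

**Route**

Step 1
Reactants: 1 2-bromo-3-methoxyaniline; 2 N-bromosuccinimide
Product: 3 2,4-dibromo-3-methoxyaniline
Conditions: NBS (1.0 equiv), DMF, −10 → 0 °C, dark
Reagents that add atoms: N-bromosuccinimide, O=C1CCC(=O)N1Br
Why: Electrophilic aromatic bromination (NBS/DMF para-bromination of a free aniline), in which the amino group as the strongest donor should direct bromine to C4, para to it and ortho to the methoxy group, while one equivalent at low temperature should hold back a second bromination at C6.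

Step 2
Reactants: 3 2,4-dibromo-3-methoxyaniline; 4 methanesulfonyl chloride
Product: 5 N-(2,4-dibromo-3-methoxyphenyl)methanesulfonamide
Conditions: MsCl (1.2 equiv), pyridine, CH2Cl2, 0 °C → rt
Reagents that add atoms: methanesulfonyl chloride, CS(=O)(=O)Cl
Why: N-sulfonylation of a primary aniline with a sulfonyl chloride in pyridine, which should stop at the mono-sulfonamide because the ortho bromine hinders a second sulfonylation.

Step 3
Reactants: 5 N-(2,4-dibromo-3-methoxyphenyl)methanesulfonamide; 6 2-bromo-1,1-diethoxyethane (bromoacetaldehyde diethyl acetal)
Product: 7 N-(2,4-dibromo-3-methoxyphenyl)-N-(2,2-diethoxyethyl)methanesulfonamide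
Conditions: Cs2CO3 (1.5 equiv), bromoacetal (1.5 equiv), DMF, 100 °C
Reagents that add atoms: 2-bromo-1,1-diethoxyethane, CCOC(CBr)OCC
Why: Carbonate-mediated SN2 N-alkylation of the acidic N-aryl sulfonamide N–H with the primary bromide, heated in DMF because the β,β-dialkoxy bromide is a slow electrophile, under which the acetal and the aryl bromides are inert.

Step 4
Reactants: 7 N-(2,4-dibromo-3-methoxyphenyl)-N-(2,2-diethoxyethyl)methanesulfonamide
Product: 10 5,7-dibromo-6-methoxy-1-(methylsulfonyl)-1H-indole, via oxocarbenium ion 8 (not isolated), via 3-ethoxyindoline 9 (not isolated)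
Conditions: TiCl4 (2.0 equiv), 1,2-dichloroethane, 0 °C → 80 °C; then aq. NaHCO3
Reagents that add atoms: none
Why: TiCl4 should ionise one ethoxy group of the acetal to the N-tethered oxocarbenium ion 8, whose carbon is attacked by the arene carbon ortho to nitrogen (the future C3a) in an intramolecular Friedel–Crafts alkylation that forms C3–C3a and gives 3-ethoxyindoline 9, and Lewis-acid-promoted loss of the second ethanol then aromatises the pyrrole ring. The closest known reaction type is the Lewis-acid cyclisation of N-sulfonyl-N-arylaminoacetaldehyde acetals to N-sulfonylindoles, an indole counterpart of the Pomeranz–Fritsch closure. The one ring closed, the five-membered pyrrole ring, forms in a 5-exo-trig mode with respect to the C=O+ bond, the arene π bond lying inside the new ring. No stereocentre remains, since C3 of 9 is formed racemic and becomes sp2 on elimination. The step needs regioselectivity and ring closure in preference to intermolecular reaction: the other carbon ortho to nitrogen carries bromine, the attacked carbon is para to the methoxy donor, the solvent is not a Friedel–Crafts partner, and the mesyl group keeps nitrogen from binding titanium and shields the indole formed from acid-induced oligomerisation. The two bromines, both meta to the reacting carbon, and the twisted methoxy group slow the closure, which is why an excess of TiCl4 and heating are proposed.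

Step 5
Reactants: 10 5,7-dibromo-6-methoxy-1-(methylsulfonyl)-1H-indole; 11 bromine
Product: 12 3,5,7-tribromo-6-methoxy-1-(methylsulfonyl)-1H-indole
Conditions: Br2 (1.05 equiv), CH2Cl2, 0 °C → rt; then aq. Na2S2O3
Reagents that add atoms: bromine, BrBr
Why: Electrophilic bromination of an N-sulfonylindole, which is known to take place at C3 of the enamide-like C2=C3 bond, and which should stop at monobromination because the sulfonyl group tempers the ring and C4, the only free benzenoid carbon, is meta to the methoxy group and flanked by bromine.

Step 6
Reactants: 12 3,5,7-tribromo-6-methoxy-1-(methylsulfonyl)-1H-indole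
Product: 13 3,5,7-tribromo-6-methoxy-1H-indole
Conditions: aq. KOH (4 equiv), THF/MeOH, 50 °C; then aq. NH4Cl
Reagents that add atoms: none
Why: Base-mediated cleavage of an N-sulfonylindole by nucleophilic attack at sulfur with the indolide as leaving group (made better by the three bromines), under which the C–Br bonds and the methyl ether should be inert.

**Compound list**
1 | 2-bromo-3-methoxyaniline | COc1cccc(N)c1Br | starting material
2 | N-bromosuccinimide | O=C1CCC(=O)N1Br | starting material
3 | 2,4-dibromo-3-methoxyaniline | COc1c(Br)ccc(N)c1Br | intermediate
4 | methanesulfonyl chloride | CS(=O)(=O)Cl | starting material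
5 | N-(2,4-dibromo-3-methoxyphenyl)methanesulfonamide | COc1c(Br)ccc(NS(C)(=O)=O)c1Br | intermediate
6 | 2-bromo-1,1-diethoxyethane (bromoacetaldehyde diethyl acetal) | CCOC(CBr)OCC | starting material
7 | N-(2,4-dibromo-3-methoxyphenyl)-N-(2,2-diethoxyethyl)methanesulfonamide | COc1c(Br)ccc(N(CC(OCC)OCC)S(C)(=O)=O)c1Br | intermediate
8 | O-ethyl oxocarbenium ion of N-(2,4-dibromo-3-methoxyphenyl)-N-(2-oxoethyl)methanesulfonamide (not isolated) | CC[O+]=CCN(c1ccc(Br)c(OC)c1Br)S(C)(=O)=O | intermediate
9 | 5,7-dibromo-3-ethoxy-6-methoxy-1-(methylsulfonyl)indoline (racemic, not isolated) | CCOC1CN(S(C)(=O)=O)c2c(Br)c(OC)c(Br)cc21 | intermediate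
10 | 5,7-dibromo-6-methoxy-1-(methylsulfonyl)-1H-indole | COc1c(Br)cc2ccn(S(C)(=O)=O)c2c1Br | intermediate
11 | bromine | BrBr | starting material
12 | 3,5,7-tribromo-6-methoxy-1-(methylsulfonyl)-1H-indole | COc1c(Br)cc2c(Br)cn(S(C)(=O)=O)c2c1Br | intermediate
13 | 3,5,7-tribromo-6-methoxy-1H-indole | COc1c(Br)cc2c(Br)c[nH]c2c1Br | target

**Total step count:** 6
**Longest linear sequence:** 6 steps (1 → 3 → 5 → 7 → 10 → 12 → 13)

**Steps most likely to fail**

Step 4 (key step). The arene is deactivated by two bromines and its methoxy group is twisted out of conjugation. The oxocarbenium ion may therefore be consumed by intermolecular reaction, hydrolysis to the aldehyde or oligomerisation before it closes the ring.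
Fallback: this sets out from aniline 3 and makes the same C3a–C3 bond by cross-coupling instead of electrophilic substitution.
- Iodination of 3 (NIS, cat. TFA, MeCN, rt) at the only remaining carbon ortho or para to the amino group should give 2,4-dibromo-6-iodo-3-methoxyaniline F1.
- Sonogashira coupling with trimethylsilylacetylene (PdCl2(PPh3)2, CuI, Et3N, THF, rt) should be selective for the C–I bond and give 2,4-dibromo-3-methoxy-6-[(trimethylsilyl)ethynyl]aniline F2.
- TBAF in refluxing THF should remove the silyl group to 2,4-dibromo-6-ethynyl-3-methoxyaniline F3 (not isolated) and promote its 5-endo-dig hydroamination to 5,7-dibromo-6-methoxy-1H-indole F4.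
- Bromination of the free indole at C3 with N-bromosuccinimide 2 (DMF, 0 °C) comes back to the route at target 13.

Step 1. Bromine may also attack C6 (ortho to the amino group, para to the methoxy group) and a second bromination may follow, so the wanted isomer may have to be separated from close-running isomers.
Fallback: this sets out from N-bromosuccinimide 2, used on an arene whose competing position is blocked by a carboxyl group.
- Methyl 2-amino-4-methoxybenzoate F5 is dibrominated (NBS 2, 2.1 equiv, DMF, rt) at C3 and C5, the only carbons activated by both donors, to give methyl 2-amino-3,5-dibromo-4-methoxybenzoate F6.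
- Saponification (NaOH, MeOH/H2O, reflux, then acid) gives 2-amino-3,5-dibromo-4-methoxybenzoic acid F7.
- Acid-promoted protodecarboxylation of this anthranilic acid (aq. H2SO4, reflux; ipso protonation at the carbon ortho to NH2 and para to OMe) comes back to the route at aniline 3.

Step 3. SN2 displacement on the β,β-dialkoxy bromide by a hindered, weakly nucleophilic sulfonamide anion may be too slow. At the temperature needed the bromoacetal may be lost by elimination before alkylation is complete.
Fallback: this sets out from sulfonamide 5 and forms the same N–C bond by redox condensation. A Mitsunobu reaction of 5 with commercial 2,2-diethoxyethanol (PPh3, DIAD, THF, 0 °C → rt) uses the sulfonamide N–H as the acidic partner and needs no heating. It comes back to the route at acetal 7 without any new intermediate.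

**Further compounds**
F1 | step 4 | 2,4-dibromo-6-iodo-3-methoxyaniline | COc1c(Br)cc(I)c(N)c1Br
F2 | step 4 | 2,4-dibromo-3-methoxy-6-[(trimethylsilyl)ethynyl]aniline | COc1c(Br)cc(C#C[Si](C)(C)C)c(N)c1Br
F3 | step 4 | 2,4-dibromo-6-ethynyl-3-methoxyaniline | COc1c(Br)cc(C#C)c(N)c1Br
F4 | step 4 | 5,7-dibromo-6-methoxy-1H-indole | COc1c(Br)cc2cc[nH]c2c1Br
F5 | step 1 | methyl 2-amino-4-methoxybenzoate | COC(=O)c1ccc(OC)cc1N
F6 | step 1 | methyl 2-amino-3,5-dibromo-4-methoxybenzoate | COC(=O)c1cc(Br)c(OC)c(Br)c1N
F7 | step 1 | 2-amino-3,5-dibromo-4-methoxybenzoic acid | Nc1c(Br)c(OC)c(Br)cc1C(=O)O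
F0 | step 3 | none | none
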